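The route rests on cutting C13–C14 (chain numbered from the ester carbonyl C1 to C17, the CH2 on the furan): the sp3–sp2 bond of the skipped 1,5-diene repeat between the homoallylic CH2 of the C10=C11 alkene and the methyl-bearing carbon of the C14=C15 alkene beside the 3-furyl ring. A Ni-electrocatalytic decarboxylative alkenylation makes this bond and joins both halves in one operation: an N-hydroxyphthalimide ester carrying one extra carboxyl carbon on C13 loses CO2, and the C13 radical is captured by nickel holding the (E)-alkenyl iodide, whose geometry becomes that of C14=C15. The precursor is the complete C1–C13 triene redox-active ester, its C6 acid masked as a 2-(trimethylsilyl)ethyl (TMSE) ester.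

Key step: step 14

Remark (assumption): the target has no stereocentre and is achiral, so "single isomer" is taken as the drawn geometry 2E, 6Z (CO2H cis to C8), 10E, 14E; the target numbering above is used throughout.

Step 1
Reactants: 1 pent-3-yn-1-ol
Product: 2 5-iodopent-2-yne
Conditions: I2, PPh3, imidazole, CH2Cl2, 0 °C to rt
Reagents that add atoms: iodine, II
Why: Appel-type iodination, in which the alcohol is activated as an alkoxyphosphonium ion and displaced by iodide in an SN2 reaction that leaves the internal alkyne untouched.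

Step 2
Reactants: 2 5-iodopent-2-yne; 3 3-bromofuran
Product: 5 3-(pent-3-yn-1-yl)furan, via alkylzinc iodide 4 (not isolated)
Conditions: Zn dust (activated), LiCl, THF, 40 °C; then 3, Pd(OAc)2 (cat.), SPhos (cat.), THF, rt to 50 °C
Reagents that add atoms: none
Why: LiCl-promoted zinc insertion into the primary C–I bond followed by a Negishi sp3–sp2 cross-coupling with the heteroaryl bromide, both of which tolerate the internal alkyne.

Step 3
Reactants: 5 3-(pent-3-yn-1-yl)furan
Product: 7 (E)-3-(4-iodopent-3-en-1-yl)furan, via alkenylzirconocene chloride 6 (not isolated)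
Conditions: Cp2Zr(H)Cl (2 equiv), THF, rt to 50 °C; then I2, THF, 0 °C
Reagents that add atoms: iodine, II
Why: Hydrozirconation with excess Schwartz reagent is a syn addition that equilibrates to the less hindered regioisomer with Zr on the methyl-bearing carbon, and iodinolysis with retention should give the (E)-2-iodo-2-alkene with iodine trans to the furylethyl chain.

Step 4
Reactants: 8 2-(trimethylsilyl)ethanol; 9 bromoacetyl bromide
Product: 10 2-(trimethylsilyl)ethyl 2-bromoacetate
Conditions: pyridine, CH2Cl2, 0 °C
Reagents that add atoms: none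
Why: Esterification by nucleophilic acyl substitution at the acid bromide, which is far faster than displacement of the α-bromide.

Step 5
Reactants: 10 2-(trimethylsilyl)ethyl 2-bromoacetate; 11 diphenyl phosphite
Product: 12 2-(trimethylsilyl)ethyl 2-(diphenoxyphosphoryl)acetate
Conditions: Et3N, CH2Cl2, 0 °C to rt
Reagents that add atoms: none
Why: Michaelis–Becker-type P-alkylation in the Ando manner, in which the amine salt of the acidic diaryl H-phosphonate displaces the activated α-bromide to give the diaryl phosphonoacetate.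

Step 6
Reactants: 12 2-(trimethylsilyl)ethyl 2-(diphenoxyphosphoryl)acetate; 13 acrolein; 14 methyl 2-(triphenylphosphoranylidene)propanoate
Product: 16 1-methyl 7-[2-(trimethylsilyl)ethyl] (2E)-6-(diphenoxyphosphoryl)-2-methylhept-2-enedioate (racemic), via aldehyde 15 (not isolated)
Conditions: 13, DBU (10 mol%), THF, −20 °C; AcOH (10 mol%); then 14, CH2Cl2, rt
Reagents that add atoms: none
Why: Base-catalysed Michael addition of the doubly activated C–H of 12 to acrolein followed by a Wittig reaction of the aldehyde with the α-methyl stabilised ylide, which is E-selective (2E); the stereocentre at the phosphonate carbon forms racemic and is destroyed in step 10.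

Step 7
Reactants: 17 4-[(tert-butyldimethylsilyl)oxy]butanal; 18 isopropenylmagnesium bromide
Product: 19 6-[(tert-butyldimethylsilyl)oxy]-2-methylhex-1-en-3-ol (racemic)
Conditions: THF, −78 to 0 °C; aq. NH4Cl
Reagents that add atoms: none
Why: Grignard 1,2-addition to the aldehyde gives the racemic isopropenyl carbinol, whose stereocentre is consumed in step 8.

Step 8
Reactants: 19 6-[(tert-butyldimethylsilyl)oxy]-2-methylhex-1-en-3-ol; 20 triethyl orthoacetate
Product: 22 ethyl (4E)-8-[(tert-butyldimethylsilyl)oxy]-4-methyloct-4-enoate, via ketene acetal 21 (not isolated)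
Conditions: 20 (excess), EtCO2H (cat.), 140 °C, EtOH distilled off
Reagents that add atoms: none
Why: Johnson–Claisen rearrangement, in which ketene acetal 21 reacts through a chair transition state with the silyloxypropyl group equatorial and should thereby set the (E)-trisubstituted alkene that becomes C10=C11.

Step 9
Reactants: 22 ethyl (4E)-8-[(tert-butyldimethylsilyl)oxy]-4-methyloct-4-enoate
Product: 23 (4E)-8-[(tert-butyldimethylsilyl)oxy]-4-methyloct-4-enal
Conditions: DIBAL-H (1.05 equiv), CH2Cl2, −78 °C; Rochelle salt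
Reagents that add atoms: none
Why: DIBAL-H half-reduction of the ester at −78 °C, where the aluminium hemiacetal survives until work-up and so releases the aldehyde without over-reduction.

Step 10
Reactants: 16 1-methyl 7-[2-(trimethylsilyl)ethyl] (2E)-6-(diphenoxyphosphoryl)-2-methylhept-2-enedioate; 23 (4E)-8-[(tert-butyldimethylsilyl)oxy]-4-methyloct-4-enal
Product: 24 methyl (2E,6Z,10E)-14-[(tert-butyldimethylsilyl)oxy]-2,10-dimethyl-6-{[2-(trimethylsilyl)ethoxy]carbonyl}tetradeca-2,6,10-trienoate
Conditions: NaH, THF, 0 °C; then 23, −78 to 0 °C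
Reagents that add atoms: none
Why: Ando-type Z-selective Horner–Wadsworth–Emmons olefination, in which the electron-poor diaryl phosphonate eliminates quickly from the kinetically formed syn adduct so that the TMSE ester should end cis to the C8 chain (6Z).

Step 11
Reactants: 24 methyl (2E,6Z,10E)-14-[(tert-butyldimethylsilyl)oxy]-2,10-dimethyl-6-{[2-(trimethylsilyl)ethoxy]carbonyl}tetradeca-2,6,10-trienoate
Product: 25 methyl (2E,6Z,10E)-14-hydroxy-2,10-dimethyl-6-{[2-(trimethylsilyl)ethoxy]carbonyl}tetradeca-2,6,10-trienoate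
Conditions: CSA (cat.), MeOH/CH2Cl2, 0 °C
Reagents that add atoms: none
Why: Acid-catalysed methanolysis (desilylation) of the primary TBS ether, to which both esters and the alkenes are inert at 0 °C.

Step 12
Reactants: 25 methyl (2E,6Z,10E)-14-hydroxy-2,10-dimethyl-6-{[2-(trimethylsilyl)ethoxy]carbonyl}tetradeca-2,6,10-trienoate
Product: 26 (4E,8Z,12E)-14-methoxy-5,13-dimethyl-14-oxo-9-{[2-(trimethylsilyl)ethoxy]carbonyl}tetradeca-4,8,12-trienoic acid
Conditions: TEMPO (cat.), PhI(OAc)2, MeCN/H2O, rt
Reagents that add atoms: water, O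
Why: TEMPO/PhI(OAc)2 (oxoammonium) oxidation in aqueous acetonitrile takes the primary alcohol through the aldehyde hydrate to the acid and does not touch trisubstituted alkenes or enoates.

Step 13
Reactants: 26 (4E,8Z,12E)-14-methoxy-5,13-dimethyl-14-oxo-9-{[2-(trimethylsilyl)ethoxy]carbonyl}tetradeca-4,8,12-trienoic acid; 27 N-hydroxyphthalimide
Product: 28 1,3-dioxoisoindolin-2-yl (4E,8Z,12E)-14-methoxy-5,13-dimethyl-14-oxo-9-{[2-(trimethylsilyl)ethoxy]carbonyl}tetradeca-4,8,12-trienoate
Conditions: DIC, DMAP (cat.), CH2Cl2, rt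
Reagents that add atoms: none
Why: Carbodiimide (Steglich-type) esterification of the only free carboxylic acid with N-hydroxyphthalimide gives the redox-active ester.

Step 14
Reactants: 28 1,3-dioxoisoindolin-2-yl (4E,8Z,12E)-14-methoxy-5,13-dimethyl-14-oxo-9-{[2-(trimethylsilyl)ethoxy]carbonyl}tetradeca-4,8,12-trienoate; 7 (E)-3-(4-iodopent-3-en-1-yl)furan
Product: 29 methyl (2E,6Z,10E,14E)-17-(furan-3-yl)-2,10,14-trimethyl-6-{[2-(trimethylsilyl)ethoxy]carbonyl}heptadeca-2,6,10,14-tetraenoate
Conditions: NiCl2·6H2O (10 mol%), 2,2'-bipyridine (10 mol%), AgNO3 (0.3 equiv), LiCl, DMF, Mg(+)/RVC(−), constant current, undivided cell, rt; 7 in 1.5-fold excess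
Reagents that add atoms: none
Why: Cathodically generated low-valent (bpy)Ni inserts into the C14–I bond of 7 with retention, while single-electron reduction of the phthalimide ester of 28 (by Ni(I) or at the silver-nanoparticle-coated cathode formed in situ) expels CO2 and phthalimide anion to leave the primary C13 radical; capture of this radical by the alkenyl–Ni(II) species and reductive elimination from Ni(III) forge C13–C14, with the Mg anode supplying the electrons. The closest known reaction type is the Ni-electrocatalytic decarboxylative alkenylation of redox-active esters with alkenyl halides, a reductive cross-electrophile coupling used for modular assembly of polyene terpenoids. No ring is closed and no stereocentre is created. The step needs retention at C14=C15, secured by stereoretentive oxidative addition and reductive elimination at the sp2 carbon of the E-iodide, and preservation of C10=C11, secured if trapping of the homoallylic radical by nickel outruns its reversible 3-exo closure. Cross-coupling over homocoupling follows from the different activation modes of the two partners (two-electron oxidative addition versus one-electron fragmentation), and the conjugated esters, the TMSE group and the 3-alkylfuran are not reduced at the mild potential that the nickel mediator requires.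

Step 15
Reactants: 29 methyl (2E,6Z,10E,14E)-17-(furan-3-yl)-2,10,14-trimethyl-6-{[2-(trimethylsilyl)ethoxy]carbonyl}heptadeca-2,6,10,14-tetraenoate
Product: 30 furospongin-4
Conditions: TBAF, THF, 0 °C to rt; cold dilute aq. HCl (pH 3)
Reagents that add atoms: none
Why: Fluoride attacks silicon and triggers β-elimination of the 2-(trimethylsilyl)ethyl ester (fluoride-induced fragmentation), which frees the C6 acid while the methyl ester, the furan and all four alkene geometries are untouched.

Compound list
1 | pent-3-yn-1-ol | CC#CCCO | starting material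
2 | 5-iodopent-2-yne | CC#CCCI | intermediate
3 | 3-bromofuran | Brc1ccoc1 | starting material
4 | (pent-3-yn-1-yl)zinc iodide | CC#CCC[Zn]I | intermediate
5 | 3-(pent-3-yn-1-yl)furan | CC#CCCc1ccoc1 | intermediate
6 | chlorobis(cyclopentadienyl)[(E)-5-(furan-3-yl)pent-2-en-2-yl]zirconium | C/C(=C\CCc1ccoc1)[Zr](Cl)(C1C=CC=C1)C1C=CC=C1 | intermediate
7 | (E)-3-(4-iodopent-3-en-1-yl)furan | C/C(I)=C\CCc1ccoc1 | intermediate
8 | 2-(trimethylsilyl)ethanol | C[Si](C)(C)CCO | starting material
9 | bromoacetyl bromide | BrCC(Br)=O | starting material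
10 | 2-(trimethylsilyl)ethyl 2-bromoacetate | C[Si](C)(C)CCOC(=O)CBr | intermediate
11 | diphenyl phosphite | O=[PH](Oc1ccccc1)Oc1ccccc1 | starting material
12 | 2-(trimethylsilyl)ethyl 2-(diphenoxyphosphoryl)acetate | C[Si](C)(C)CCOC(=O)CP(=O)(Oc1ccccc1)Oc1ccccc1 | intermediate
13 | acrolein | C=CC=O | starting material
14 | methyl 2-(triphenylphosphoranylidene)propanoate | COC(=O)C(C)=P(c1ccccc1)(c1ccccc1)c1ccccc1 | starting material
15 | 2-(trimethylsilyl)ethyl 2-(diphenoxyphosphoryl)-5-oxopentanoate (racemic) | C[Si](C)(C)CCOC(=O)C(CCC=O)P(=O)(Oc1ccccc1)Oc1ccccc1 | intermediate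
16 | 1-methyl 7-[2-(trimethylsilyl)ethyl] (2E)-6-(diphenoxyphosphoryl)-2-methylhept-2-enedioate (racemic) | COC(=O)/C(C)=C/CCC(C(=O)OCC[Si](C)(C)C)P(=O)(Oc1ccccc1)Oc1ccccc1 | intermediate
17 | 4-[(tert-butyldimethylsilyl)oxy]butanal | CC(C)(C)[Si](C)(C)OCCCC=O | starting material
18 | isopropenylmagnesium bromide | C=C(C)[Mg]Br | starting material
19 | 6-[(tert-butyldimethylsilyl)oxy]-2-methylhex-1-en-3-ol (racemic) | C=C(C)C(O)CCCO[Si](C)(C)C(C)(C)C | intermediate
20 | triethyl orthoacetate | CCOC(C)(OCC)OCC | starting material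
21 | 6-[(tert-butyldimethylsilyl)oxy]-3-[(1-ethoxyvinyl)oxy]-2-methylhex-1-ene (ketene acetal, racemic) | C=C(OCC)OC(CCCO[Si](C)(C)C(C)(C)C)C(C)=C | intermediate
22 | ethyl (4E)-8-[(tert-butyldimethylsilyl)oxy]-4-methyloct-4-enoate | CCOC(=O)CC/C(C)=C/CCCO[Si](C)(C)C(C)(C)C | intermediate
23 | (4E)-8-[(tert-butyldimethylsilyl)oxy]-4-methyloct-4-enal | O=CCC/C(C)=C/CCCO[Si](C)(C)C(C)(C)C | intermediate
24 | methyl (2E,6Z,10E)-14-[(tert-butyldimethylsilyl)oxy]-2,10-dimethyl-6-{[2-(trimethylsilyl)ethoxy]carbonyl}tetradeca-2,6,10-trienoate | COC(=O)/C(C)=C/CC/C(=C/CC/C(C)=C/CCCO[Si](C)(C)C(C)(C)C)C(=O)OCC[Si](C)(C)C | intermediate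
25 | methyl (2E,6Z,10E)-14-hydroxy-2,10-dimethyl-6-{[2-(trimethylsilyl)ethoxy]carbonyl}tetradeca-2,6,10-trienoate | COC(=O)/C(C)=C/CC/C(=C/CC/C(C)=C/CCCO)C(=O)OCC[Si](C)(C)C | intermediate
26 | (4E,8Z,12E)-14-methoxy-5,13-dimethyl-14-oxo-9-{[2-(trimethylsilyl)ethoxy]carbonyl}tetradeca-4,8,12-trienoic acid | COC(=O)/C(C)=C/CC/C(=C/CC/C(C)=C/CCC(=O)O)C(=O)OCC[Si](C)(C)C | intermediate
27 | N-hydroxyphthalimide | O=C1c2ccccc2C(=O)N1O | starting material
28 | 1,3-dioxoisoindolin-2-yl (4E,8Z,12E)-14-methoxy-5,13-dimethyl-14-oxo-9-{[2-(trimethylsilyl)ethoxy]carbonyl}tetradeca-4,8,12-trienoate | COC(=O)/C(C)=C/CC/C(=C/CC/C(C)=C/CCC(=O)ON1C(=O)c2ccccc2C1=O)C(=O)OCC[Si](C)(C)C | intermediate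
29 | methyl (2E,6Z,10E,14E)-17-(furan-3-yl)-2,10,14-trimethyl-6-{[2-(trimethylsilyl)ethoxy]carbonyl}heptadeca-2,6,10,14-tetraenoate | COC(=O)/C(C)=C/CC/C(=C/CC/C(C)=C/CC/C(C)=C/CCc1ccoc1)C(=O)OCC[Si](C)(C)C | intermediate
30 | furospongin-4, (2Z,6E,10E)-13-(furan-3-yl)-2-[(3E)-5-methoxy-4-methyl-5-oxopent-3-en-1-yl]-6,10-dimethyltrideca-2,6,10-trienoic acid | COC(=O)/C(C)=C/CC/C(=C/CC/C(C)=C/CC/C(C)=C/CCc1ccoc1)C(=O)O | target

Total step count: 15.
Longest linear sequence: 9 steps (steps 4, 5, 6, 10, 11, 12, 13, 14, 15 from 8 and 9; equally steps 7, 8, 9, 10–15 from 17).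

Steps most likely to fail

1. Step 14. The partners may be consumed at the cathode before they cross-couple (hydrodeiodination or homocoupling of the alkenyl iodide, reduction of the ester to the alkane). Slow radical capture would also let the C10=C11 geometry leak through reversible 3-exo closure of the homoallylic radical. Fallback, setting out from 7 and 28: iodine–lithium exchange of 7 (t-BuLi, Et2O, −78 °C) and transmetalation with ZnCl2 would give (E)-[5-(furan-3-yl)pent-2-en-2-yl]zinc chloride F1. F1 is then coupled with 28 in a thermal, non-electrochemical Ni-catalysed decarboxylative alkenylation of Negishi type (Ni(acac)2, 2,2'-bipyridine, THF/DMF, rt), in which a preformed alkenyl nucleophile replaces the reductive cross-electrophile manifold. The fallback comes back to the route at 29.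

2. Step 10. Kinetic control may be lost: reversible addition of the hindered α-branched diaryl phosphonate would let the 6E isomer (ester trans to C8) form. Fallback, setting out from 10: an Arbuzov reaction with tris(2,2,2-trifluoroethyl) phosphite (neat, heat) would give 2-(trimethylsilyl)ethyl 2-[bis(2,2,2-trifluoroethoxy)phosphoryl]acetate F2. Michael addition of F2 to 13 would give 2-(trimethylsilyl)ethyl 2-[bis(2,2,2-trifluoroethoxy)phosphoryl]-5-oxopentanoate F3, and a Wittig reaction with 14 would give 1-methyl 7-[2-(trimethylsilyl)ethyl] (2E)-6-[bis(2,2,2-trifluoroethoxy)phosphoryl]-2-methylhept-2-enedioate F4. A Still–Gennari olefination of 23 with F4 (KHMDS, 18-crown-6, THF, −78 °C), in which a dissociated potassium enolate and the trifluoroethyl esters enforce Z-selectivity, comes back to the route at 24.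

3. Step 6. Double Michael addition, polymerisation of acrolein, or a competing Horner–Wadsworth–Emmons or aldol reaction of the free aldehyde under base may drain the material before the Wittig step. Fallback, setting out from 12: C-alkylation with 2-(2-bromoethyl)-1,3-dioxolane (NaH, DMSO, rt) would give 2-(trimethylsilyl)ethyl 2-(diphenoxyphosphoryl)-4-(1,3-dioxolan-2-yl)butanoate F5, so the aldehyde is never exposed to base. Mild acetal hydrolysis (aq. HCl, acetone) comes back to the route at 15, which is taken on with 14 to 16 as in step 6.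

Further compounds
F1 | step 14 | (E)-[5-(furan-3-yl)pent-2-en-2-yl]zinc chloride | C/C([Zn]Cl)=C\CCc1ccoc1
F2 | step 10 | 2-(trimethylsilyl)ethyl 2-[bis(2,2,2-trifluoroethoxy)phosphoryl]acetate | C[Si](C)(C)CCOC(=O)CP(=O)(OCC(F)(F)F)OCC(F)(F)F
F3 | step 10 | 2-(trimethylsilyl)ethyl 2-[bis(2,2,2-trifluoroethoxy)phosphoryl]-5-oxopentanoate (racemic) | C[Si](C)(C)CCOC(=O)C(CCC=O)P(=O)(OCC(F)(F)F)OCC(F)(F)F
F4 | step 10 | 1-methyl 7-[2-(trimethylsilyl)ethyl] (2E)-6-[bis(2,2,2-trifluoroethoxy)phosphoryl]-2-methylhept-2-enedioate (racemic) | COC(=O)/C(C)=C/CCC(C(=O)OCC[Si](C)(C)C)P(=O)(OCC(F)(F)F)OCC(F)(F)F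
F5 | step 6 | 2-(trimethylsilyl)ethyl 2-(diphenoxyphosphoryl)-4-(1,3-dioxolan-2-yl)butanoate (racemic) | C[Si](C)(C)CCOC(=O)C(CCC1OCCO1)P(=O)(Oc1ccccc1)Oc1ccccc1
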